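## The problem

The target is luteolin (rings A, C and B) carrying at C8 of ring A a 2‑carboxy‑5,6‑dihydroxyphenyl group (ring D, numbered C1''–C6'' from the carboxyl‑bearing carbon). The central task is the C8–C2'' biaryl bond, which has four ortho substituents: O7 and the C8a–O1 oxygen on ring A, the carboxyl at C1'' and the hydroxyl at C3'' on ring D. Attaching ring D to a finished 5,7‑dioxygenated flavone meets two obstacles: the two free positions of ring A, C6 and C8, are electronically almost alike, and a tetra‑ortho coupling is sterically costly. There are no stereocentres; only the hindered axis could be a stereo element, and it carries no descriptor, so nothing in the route has to control configuration. The molecule has six phenolic hydroxyls, two of them in catechols, which oxidise readily in base and air, so the phenols should stay masked until the last steps. The carboxyl at C1'' sits next to O7 across the axis and can close to a six‑membered lactone; this tendency has to be either suppressed or used. The enabling feature is the pattern of ring A: C8 carries ring D and lies between the oxygenated carbons C7 and C8a, and the third oxygen, at C5, is para to C8. This 2‑aryl‑phloroglucinol pattern with three distinguishable oxygens is what the benzannulation of an alkoxy‑substituted vinylketene with an aryl ynol ether delivers, the aryl–alkyne bond becoming the biaryl bond.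

## Retrosynthesis

**Target 24 back to 22.** The last bonds cut are the five alkyl–oxygen bonds of the ethers and, formally, the ester bond between O7 and the ring D carboxyl. Holding the carboxyl and O7 together as the lactone of 23 and 22 protects both without any added atoms; the alternative, a separate ester and a separate O7 ether, would cost two further protecting groups. The lactone has O1 and the C3'' oxygen facing each other in its bay region, so it is strained and should open readily with hydroxide. The forward steps must cleave four methyl ethers and one ethyl ether of 22 without harming lactone or pyranone, and then open 23 under exclusion of air.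

**22 back to 18 and 19.** Ring C is cut at O1–C2 and C2–C3, giving the 1,3‑diketone 21 and then the ortho‑hydroxyacetophenone 18 plus 3,4‑dimethoxybenzoyl chloride 19. A chalcone route would need aqueous hydroxide and an oxidative cyclisation, and hydroxide opens the lactone. Acylation of the dianion 20 uses only a hindered amide base at low temperature. This cut removes ring B and ring C in two steps and leaves a tricyclic lactone.

**18 back to 16.** The C4–C4a bond (the acetyl group) is cut. Ring A of 16 has two free positions, one ortho and one para to its single free hydroxyl. The forward reaction must choose the ortho one, which is asked of boron chelation of the ortho‑hydroxy ketone (17). Introducing the acetyl group earlier, on an open biaryl, would offer no such handle.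

**16 back to 14.** The lactone C–O bond and the O–Si bond are cut, giving resorcinol 15 and then the silyl ether 14. Removing silicon first makes the two hydroxyls flanking the biaryl bond equivalent, so lactonisation of 15 can only give 16. It also keeps the bulky silyl group out of the bay region of the lactone. The oxygen born as the free hydroxyl of 14 is counted as O7 and the silylated one as O1.

**14 back to 8 and 9 (key disconnection).** Ring A is cut at C7–C8, C4a–C8a and C6–C7, giving the ring D siloxyalkyne 8 and 3‑ethoxycyclobut‑2‑en‑1‑one 9. Against a tetra‑ortho biaryl coupling, this cut never forms the hindered bond by coupling; it exists in 8 as an unhindered aryl–alkyne bond and ring A is grown around it. The position of ring D between two oxygens is fixed by the polarity of the ynol ether, so the C6/C8 question does not arise. The precursor has one ring and no biaryl. The forward reaction must give one orientation of ketene–alkyne addition and must tolerate the ortho ester.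

**8 back to 1 and 3.** The O–Si and C(sp)–O bonds are cut to the terminal alkyne 5 (acetylide oxidation to ynolate 7 via 6), then the C(sp)–C(aryl) bond to bromide 2 and trimethylsilylacetylene 3 via 4, and finally the ester bond to 2‑bromo‑3,4‑dimethoxybenzoic acid 1. A tert‑butyl ester is chosen for ring D for three reasons:
- it resists the amide base, the peroxide anion and the ynolate in the step to 8;
- it does not lactonise onto the phenol during the benzannulation;
- it leaves under acid exactly when the lactone is wanted.

## Roads not taken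

**Alternative 1:** Ring A is cut at C8–C8a and C4a–C5. A Brassard‑type diene A2 carrying ring D on its terminal carbon would add to the C5=C6 bond of the 5‑sulfinyl‑2‑aryl‑4‑pyranone A3. Loss of sulfenic acid, methanol and silanol would give flavone A1.
- Merits: the route is convergent, rings B and C arrive complete, the 5‑hydroxy/7‑methoxy pattern follows from diene polarity, and A1 is about two steps from the target with no lactone detour.
- Weak points: the di‑ortho‑substituted ring D sits on the very diene carbon that must bond to C8a. The C5=C6 bond of a 4‑pyranone is a reluctant dienophile even with sulfinyl activation. A2 and A3 each need several steps, and A2 must hold a defined diene geometry.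
- Comparison: if the cycloaddition worked, this road would be shorter after the key step (two steps against seven) and more convergent; that advantage is real. The chosen plan sets against it a ketene adding to a linear alkyne, with low steric demand at the aryl‑bearing carbon, an irreversible cascade ending in aromatisation, and a precursor 8 that needs only four steps.

**Alternative 2:** The C8–C2'' bond is cut on a preformed flavone. The 7‑O‑(2‑bromo‑3,4‑dimethoxybenzoyl) ester A5 would cyclise under Pd(OAc)2, PCy3·HBF4, K2CO3 and pivalic acid to lactone A4, the methyl analogue of 22.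
- Merits: this is the shortest road. The flavone is made from commodity materials, the tether is acid 1, and A4 is two steps from the target.
- Weak points: the ester oxygen at C7 has two ortho C–H bonds, C6 and C8, and the tether reaches both through the same ring size. Either closure creates a comparable bay interaction, so nothing secures C8, and constitutional isomers that are hard to tell apart are the likely outcome. The bromide is electron‑rich and di‑ortho‑substituted, and the aryl ester may cleave under carbonate at the temperature needed.
- Comparison: in step count and convergence this road is better, by roughly five steps. The chosen plan sets against it an unambiguous constitution at C8, because the aryl–C8 bond exists before ring A does.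

**Alternative 3:** Ring D is cut at C2''–C3'' and C1''–C6''. 3‑Methoxyfuran A8 would add to the 8‑(methoxycarbonylethynyl)flavone A7, and acid would open the oxygen bridge to give phenol A6.
- Merits: flavone chemistry is done on simple substrates, the hindered biaryl is again made by ring construction, the methoxy group directs both the cycloaddition and the bridge opening, and A6 is about two steps from the target.
- Weak points: furans are poor, reversible dienes. The alkyne of A7 carries a di‑ortho‑substituted, electron‑rich aryl group on the carbon that must bond to the more substituted furan terminus. A8 is volatile and acid‑sensitive. A7 needs a C8‑selective halogenation and a propiolate coupling, both delicate.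
- Comparison: the end game is shorter than in the chosen plan. The chosen plan offers a strongly polarised, matched pair (electrophilic ketene, nucleophilic ynol ether) instead of a reluctant equilibrium cycloaddition, and a ring A that emerges with its three oxygens already differentiated.

Key step: step 5

Assumption: the target is drawn without a descriptor for the C8–C2'' axis, so it is made as the racemate of that axis should the axis prove configurationally stable.

## Route

Step 1
Reactants: 1 2-bromo-3,4-dimethoxybenzoic acid
Product: 2 tert-butyl 2-bromo-3,4-dimethoxybenzoate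
Conditions: Cl3CC(=NH)OtBu (2 equiv), BF3·OEt2 (cat.), CH2Cl2/cyclohexane, rt
Reagents that add atoms: tert-butyl 2,2,2-trichloroacetimidate, CC(C)(C)OC(=N)C(Cl)(Cl)Cl
Why: Acid-catalysed O-tert-butylation of a carboxylic acid by a trichloroacetimidate; the carboxylate oxygen is alkylated, so the crowded carbonyl carbon need not be attacked.

Step 2
Reactants: 2 tert-butyl 2-bromo-3,4-dimethoxybenzoate; 3 trimethylsilylacetylene
Product: 4 tert-butyl 3,4-dimethoxy-2-[(trimethylsilyl)ethynyl]benzoate
Conditions: PdCl2(PPh3)2 (5 mol %), CuI (10 mol %), Et3N, DMF, 80 °C, sealed tube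
Reagents that add atoms: none
Why: Sonogashira coupling; the ortho ester activates the C–Br bond for oxidative addition and the slim copper acetylide tolerates the two flanking groups.

Step 3
Reactants: 4 tert-butyl 3,4-dimethoxy-2-[(trimethylsilyl)ethynyl]benzoate
Product: 5 tert-butyl 2-ethynyl-3,4-dimethoxybenzoate
Conditions: K2CO3 (0.2 equiv), MeOH, rt
Reagents that add atoms: none
Why: Methanolysis of the C(sp)–Si bond; the tert-butyl ester is inert to methoxide at room temperature.

Step 4
Reactants: 5 tert-butyl 2-ethynyl-3,4-dimethoxybenzoate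
Product: 8 tert-butyl 3,4-dimethoxy-2-[(triisopropylsilyloxy)ethynyl]benzoate, via lithium acetylide 6 (not isolated), via lithium ynolate 7 (not isolated)
Conditions: LiN(SiMe3)2, THF, −78 °C; LiOOtBu (from tBuOOH and LiN(SiMe3)2), −78 to 0 °C; TIPSOTf, −78 to 0 °C; chromatography on Et3N-deactivated silica
Reagents that add atoms: tert-butyl hydroperoxide, CC(C)(C)OO; triisopropylsilyl trifluoromethanesulfonate, CC(C)[Si](OS(=O)(=O)C(F)(F)F)(C(C)C)C(C)C
Why: Oxidation of a lithium acetylide with lithium tert-butyl peroxide to the ynolate and O-silylation with a bulky silyl triflate (Julia-type siloxyalkyne synthesis). The tert-butyl ester resists the amide base, the peroxide anion and the ynolate, and attack of the ynolate carbon on the ortho ester would need a four-membered ring.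

Step 5
Reactants: 8 tert-butyl 3,4-dimethoxy-2-[(triisopropylsilyloxy)ethynyl]benzoate; 9 3-ethoxycyclobut-2-en-1-one
Product: 14 tert-butyl 2-[4-ethoxy-2-hydroxy-6-(triisopropylsilyloxy)phenyl]-3,4-dimethoxybenzoate, via vinylketene 10 (not isolated), via 4-vinylcyclobutenone 11 (not isolated), via dienylketene 12 (not isolated), via cyclohexadienone 13 (not isolated)
Conditions: 9 (1.5 equiv), toluene, 110 °C, sealed tube, argon
Reagents that add atoms: none
Why: Heating opens 9 by conrotatory 4π electrocyclic ring opening to vinylketene 10, whose electrophilic central carbon is attacked by the aryl-bearing carbon of ynol ether 8, so the [2+2] cycloaddition gives 4-vinylcyclobutenone 11 with the silyloxy carbon bonded to the former C2 of 9. A second 4π opening gives dienylketene 12, ring A then closes by a thermal disrotatory 6π electrocyclisation (a six-membered carbocycle, the ketene carbon bonding to the methylene terminus), and cyclohexadienone 13 tautomerises irreversibly to phenol 14. This is the Danheiser benzannulation of a cyclobutenone with a siloxyalkyne, known for making resorcinol monosilyl ethers; a 3-alkoxycyclobutenone and an aryl ynol ether are new substrates for a known reaction type. In target numbering the [2+2] event forms C7–C8 and C4a–C8a and the electrocyclisation forms C6–C7, the alkyne carbons becoming C8 and C8a. No stereocentre is created. The one selectivity needed is the orientation of the ketene–alkyne addition, and the polarisation of the ynol ether by its oxygen secures it, placing ring D between the hydroxyl and the silyloxy group with the ethoxy group para to it. The linear alkyne keeps the di-ortho-substituted ring D away from the reacting centres, the tert-butyl ester does not lactonise onto the new phenol at this temperature, and the excess of 9 allows for ketene self-condensation.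

Step 6
Reactants: 14 tert-butyl 2-[4-ethoxy-2-hydroxy-6-(triisopropylsilyloxy)phenyl]-3,4-dimethoxybenzoate
Product: 15 tert-butyl 2-(4-ethoxy-2,6-dihydroxyphenyl)-3,4-dimethoxybenzoate
Conditions: TBAF (1.1 equiv), THF, 0 °C; aq. NH4Cl
Reagents that add atoms: none
Why: Fluoride cleavage of an aryl silyl ether; the tert-butyl ester is untouched, and the two hydroxyls flanking the biaryl bond become equivalent.

Step 7
Reactants: 15 tert-butyl 2-(4-ethoxy-2,6-dihydroxyphenyl)-3,4-dimethoxybenzoate
Product: 16 3-ethoxy-1-hydroxy-9,10-dimethoxy-6H-benzo[c]chromen-6-one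
Conditions: TsOH·H2O (0.2 equiv), toluene, 90 °C
Reagents that add atoms: none
Why: Acid-catalysed loss of 2-methylpropene from the tert-butyl ester and intramolecular esterification by an ortho hydroxyl to the six-membered biaryl lactone. Either hydroxyl of 15 gives the same 16, and the remaining hydroxyl can hydrogen-bond to the bay methoxy group.

Step 8
Reactants: 16 3-ethoxy-1-hydroxy-9,10-dimethoxy-6H-benzo[c]chromen-6-one
Product: 18 2-acetyl-3-ethoxy-1-hydroxy-9,10-dimethoxy-6H-benzo[c]chromen-6-one, via difluoroboron chelate 17 (not isolated)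
Conditions: Ac2O (3 equiv), BF3·OEt2 (3 equiv), 80 °C; then NaOAc, MeOH/H2O, 65 °C
Reagents that add atoms: acetic anhydride, CC(=O)OC(C)=O
Why: Boron trifluoride-mediated C-acetylation of a phloroglucinol-type phenol (Friedel–Crafts/Fries manifold), in which the ortho-hydroxy ketone is trapped as the six-membered chelate 17. This favours C2, ortho to the free hydroxyl, over C4, para to it; aqueous acetate then frees 18.

Step 9
Reactants: 18 2-acetyl-3-ethoxy-1-hydroxy-9,10-dimethoxy-6H-benzo[c]chromen-6-one; 19 3,4-dimethoxybenzoyl chloride
Product: 21 1-(3,4-dimethoxyphenyl)-3-(3-ethoxy-1-hydroxy-9,10-dimethoxy-6-oxo-6H-benzo[c]chromen-2-yl)propane-1,3-dione, via dilithium dianion 20 (not isolated)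
Conditions: LiN(SiMe3)2 (3.5 equiv), THF, −78 to −10 °C; 19 (1.05 equiv), −78 °C to rt; aq. HCl
Reagents that add atoms: none
Why: One-flask variant of the Baker–Venkataraman synthesis: the phenoxide–enolate dianion is C-acylated by the aroyl chloride to the 1,3-diketone. The hindered amide base does not open the lactone, and the enolate carbon is para to the lactone oxygen, so it cannot reach the lactone carbonyl.

Step 10
Reactants: 21 1-(3,4-dimethoxyphenyl)-3-(3-ethoxy-1-hydroxy-9,10-dimethoxy-6-oxo-6H-benzo[c]chromen-2-yl)propane-1,3-dione
Product: 22 lactone between O7 and the ring D carboxyl of 2-[2-(3,4-dimethoxyphenyl)-5-ethoxy-7-hydroxy-4-oxo-4H-chromen-8-yl]-3,4-dimethoxybenzoic acid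
Conditions: H2SO4 (cat.), AcOH, 95 °C
Reagents that add atoms: none
Why: Acid-catalysed cyclodehydration of an ortho-hydroxyaryl 1,3-diketone to the flavone; the lactone is the favoured form under acid and is not opened.

Step 11
Reactants: 22 lactone between O7 and the ring D carboxyl of 2-[2-(3,4-dimethoxyphenyl)-5-ethoxy-7-hydroxy-4-oxo-4H-chromen-8-yl]-3,4-dimethoxybenzoic acid
Product: 23 lactone between O7 and the ring D carboxyl of 2-[2-(3,4-dihydroxyphenyl)-5,7-dihydroxy-4-oxo-4H-chromen-8-yl]-3,4-dihydroxybenzoic acid
Conditions: BBr3 (12 equiv), CH2Cl2, −78 °C to rt; H2O, 0 °C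
Reagents that add atoms: none
Why: Lewis-acid cleavage of aryl alkyl ethers by bromide attack on the O-bound alkyl group; the ethoxy group peri to the C4 carbonyl is helped by chelation, and the aryl lactone and the pyranone have no alkyl–oxygen bond to lose.

Step 12
Reactants: 23 lactone between O7 and the ring D carboxyl of 2-[2-(3,4-dihydroxyphenyl)-5,7-dihydroxy-4-oxo-4H-chromen-8-yl]-3,4-dihydroxybenzoic acid
Product: 24 2-[2-(3,4-dihydroxyphenyl)-5,7-dihydroxy-4-oxo-4H-chromen-8-yl]-3,4-dihydroxybenzoic acid
Conditions: LiOH (aq., 8 equiv), THF/H2O (degassed, argon), 0 °C to rt; 1 M HCl, 0 °C, to pH 2–3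
Reagents that add atoms: lithium hydroxide (aqueous), [Li+].[OH-]
Why: Saponification of an aryl lactone; the bay interaction between O1 and the C3'' hydroxyl twists the lactone, which should speed acyl substitution and disfavour re-closure on cold acidification.

## Compound list

1 | 2-bromo-3,4-dimethoxybenzoic acid | COc1ccc(C(=O)O)c(Br)c1OC | starting material
2 | tert-butyl 2-bromo-3,4-dimethoxybenzoate | COc1ccc(C(=O)OC(C)(C)C)c(Br)c1OC | intermediate
3 | trimethylsilylacetylene | C#C[Si](C)(C)C | starting material
4 | tert-butyl 3,4-dimethoxy-2-[(trimethylsilyl)ethynyl]benzoate | COc1ccc(C(=O)OC(C)(C)C)c(C#C[Si](C)(C)C)c1OC | intermediate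
5 | tert-butyl 2-ethynyl-3,4-dimethoxybenzoate | COc1ccc(C(=O)OC(C)(C)C)c(C#C)c1OC | intermediate
6 | tert-butyl 2-(lithioethynyl)-3,4-dimethoxybenzoate (lithium acetylide) | COc1ccc(C(=O)OC(C)(C)C)c(C#C[Li])c1OC | intermediate
7 | lithium 2-[2-(tert-butoxycarbonyl)-5,6-dimethoxyphenyl]ethynolate (lithium ynolate) | COc1ccc(C(=O)OC(C)(C)C)c(C#CO[Li])c1OC | intermediate
8 | tert-butyl 3,4-dimethoxy-2-[(triisopropylsilyloxy)ethynyl]benzoate | COc1ccc(C(=O)OC(C)(C)C)c(C#CO[Si](C(C)C)(C(C)C)C(C)C)c1OC | intermediate
9 | 3-ethoxycyclobut-2-en-1-one | CCOC1=CC(=O)C1 | starting material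
10 | 3-ethoxybuta-1,3-dien-1-one (vinylketene) | CCOC(=C)C=C=O | intermediate
11 | tert-butyl 2-[3-(1-ethoxyethenyl)-4-oxo-2-(triisopropylsilyloxy)cyclobut-1-en-1-yl]-3,4-dimethoxybenzoate (racemic) | CCOC(=C)C1C(=O)C(c2c(C(=O)OC(C)(C)C)ccc(OC)c2OC)=C1O[Si](C(C)C)(C(C)C)C(C)C | intermediate
12 | tert-butyl 2-[(3E)-5-ethoxy-1-oxo-3-(triisopropylsilyloxy)hexa-1,3,5-trien-2-yl]-3,4-dimethoxybenzoate (dienylketene) | CCOC(=C)/C=C(/O[Si](C(C)C)(C(C)C)C(C)C)C(=C=O)c1c(C(=O)OC(C)(C)C)ccc(OC)c1OC | intermediate
13 | tert-butyl 2-[4-ethoxy-6-oxo-2-(triisopropylsilyloxy)cyclohexa-1,3-dien-1-yl]-3,4-dimethoxybenzoate | CCOC1=CC(O[Si](C(C)C)(C(C)C)C(C)C)=C(c2c(C(=O)OC(C)(C)C)ccc(OC)c2OC)C(=O)C1 | intermediate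
14 | tert-butyl 2-[4-ethoxy-2-hydroxy-6-(triisopropylsilyloxy)phenyl]-3,4-dimethoxybenzoate | CCOc1cc(O)c(-c2c(C(=O)OC(C)(C)C)ccc(OC)c2OC)c(O[Si](C(C)C)(C(C)C)C(C)C)c1 | intermediate
15 | tert-butyl 2-(4-ethoxy-2,6-dihydroxyphenyl)-3,4-dimethoxybenzoate | CCOc1cc(O)c(-c2c(C(=O)OC(C)(C)C)ccc(OC)c2OC)c(O)c1 | intermediate
16 | 3-ethoxy-1-hydroxy-9,10-dimethoxy-6H-benzo[c]chromen-6-one | CCOc1cc2OC(=O)c3ccc(OC)c(OC)c3-c2c(O)c1 | intermediate
17 | difluoroboron chelate of 18 (boron bound to the C1 phenoxide oxygen and the acetyl oxygen) | CCOc1cc2OC(=O)c3ccc(OC)c(OC)c3-c2c2O[B-](F)(F)[O+]=C(C)c12 | intermediate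
18 | 2-acetyl-3-ethoxy-1-hydroxy-9,10-dimethoxy-6H-benzo[c]chromen-6-one | CCOc1cc2OC(=O)c3ccc(OC)c(OC)c3-c2c(O)c1C(C)=O | intermediate
19 | 3,4-dimethoxybenzoyl chloride | COc1ccc(C(=O)Cl)cc1OC | starting material
20 | dilithium phenoxide–enolate of 18 | CCOc1cc2OC(=O)c3ccc(OC)c(OC)c3-c2c(O[Li])c1C(=C)O[Li] | intermediate
21 | 1-(3,4-dimethoxyphenyl)-3-(3-ethoxy-1-hydroxy-9,10-dimethoxy-6-oxo-6H-benzo[c]chromen-2-yl)propane-1,3-dione | CCOc1cc2OC(=O)c3ccc(OC)c(OC)c3-c2c(O)c1C(=O)CC(=O)c1ccc(OC)c(OC)c1 | intermediate
22 | lactone between O7 and the ring D carboxyl of 2-[2-(3,4-dimethoxyphenyl)-5-ethoxy-7-hydroxy-4-oxo-4H-chromen-8-yl]-3,4-dimethoxybenzoic acid | CCOc1cc2OC(=O)c3ccc(OC)c(OC)c3-c2c2oc(-c3ccc(OC)c(OC)c3)cc(=O)c12 | intermediate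
23 | lactone between O7 and the ring D carboxyl of 2-[2-(3,4-dihydroxyphenyl)-5,7-dihydroxy-4-oxo-4H-chromen-8-yl]-3,4-dihydroxybenzoic acid | O=C1Oc2cc(O)c3c(=O)cc(-c4ccc(O)c(O)c4)oc3c2-c2c1ccc(O)c2O | intermediate
24 | 2-[2-(3,4-dihydroxyphenyl)-5,7-dihydroxy-4-oxo-4H-chromen-8-yl]-3,4-dihydroxybenzoic acid | O=C(O)c1ccc(O)c(O)c1-c1c(O)cc(O)c2c(=O)cc(-c3ccc(O)c(O)c3)oc12 | target

## Step count and risks

Total: 12 steps. Longest linear sequence: 12 steps, from 1 to 24; compounds 3, 9 and 19 are purchased.

**Step 5 (key step).** The ynol ether of 8 is conjugated with an ortho ester and flanked by two ortho substituents. Capture of vinylketene 10 may therefore be slower than ketene self-condensation or O-acylation of the product phenol. The second ring opening of 11 may also stall and call for higher temperature.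
Fallback, setting out from bromide 2 and returning at 16: 5-ethoxybenzene-1,3-diol F1 is converted with MOMCl and iPr2NEt into 1-ethoxy-3,5-bis(methoxymethoxy)benzene F2. F2 is lithiated between the two acetal groups (nBuLi, THF, 0 °C) and borylated with B(OMe)3 to [4-ethoxy-2,6-bis(methoxymethoxy)phenyl]boronic acid F3. Suzuki–Miyaura coupling of F3 with 2 (Pd(OAc)2, SPhos, K3PO4, toluene/H2O, 100 °C) gives tert-butyl 2-[4-ethoxy-2,6-bis(methoxymethoxy)phenyl]-3,4-dimethoxybenzoate F4. Acid (aqueous HCl in THF, then TsOH in hot toluene) removes both acetals and the tert-butyl group and closes the lactone to 16.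

**Step 4.** Three processes threaten it: attack of the peroxide anion or of the ynolate on the ester, silylation at carbon instead of oxygen, and acid-induced cyclisation of the ester carbonyl onto the ynol ether during isolation.
Fallback, setting out from 2 and returning at 8: carbonylation of 2 (Pd(OAc)2, 1,1'-bis(diphenylphosphino)ferrocene, CO, MeOH, Et3N, 80 °C) gives 1-tert-butyl 2-methyl 3,4-dimethoxybenzene-1,2-dicarboxylate F5. Kowalski homologation follows: LiCHBr2 (from CH2Br2 and lithium 2,2,6,6-tetramethylpiperidide, THF, −78 °C) attacks the methyl ester selectively to give tert-butyl 2-(2,2-dibromoacetyl)-3,4-dimethoxybenzoate F6. Its enolate (LiN(SiMe3)2), treated with nBuLi, undergoes bromine–lithium exchange and a 1,2-aryl shift to ynolate 7, which is silylated with TIPSOTf to 8.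

**Step 8.** Acylation at C4 (para to the hydroxyl) may compete with C2, or the O-acetate may fail to rearrange, giving a mixture of ketones that is hard to separate.
Fallback, setting out from 16 and returning at 18: magnesium-mediated ortho-formylation (MgCl2, Et3N, paraformaldehyde, MeCN, reflux) delivers formaldehyde only ortho to the phenoxide and gives 3-ethoxy-1-hydroxy-9,10-dimethoxy-6-oxo-6H-benzo[c]chromene-2-carbaldehyde F7. MeTi(OiPr)3 (THF, −20 °C), which adds to aldehydes but not to esters, gives 3-ethoxy-1-hydroxy-2-(1-hydroxyethyl)-9,10-dimethoxy-6H-benzo[c]chromen-6-one F8. Oxidation of the benzylic alcohol with MnO2 (CH2Cl2, rt) gives 18.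

**Step 12.** The lactone may re-close during acidification, and the catecholates may oxidise in air while the solution is basic. Purifying a very polar polyphenolic acid adds to the difficulty.
Fallback, setting out from 23 and returning at 24: the lactone is opened with aqueous NaOH under argon and the crude salt is benzylated exhaustively without acidification (benzyl bromide, K2CO3, DMF, 60 °C). This gives benzyl 3,4-bis(benzyloxy)-2-{5,7-bis(benzyloxy)-2-[3,4-bis(benzyloxy)phenyl]-4-oxo-4H-chromen-8-yl}benzoate F9, which can be purified on silica. Hydrogenolysis (H2, Pd/C, EtOAc/MeOH, rt) then releases 24 under neutral conditions.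

## Further compounds

F1 | step 5 | 5-ethoxybenzene-1,3-diol | CCOc1cc(O)cc(O)c1
F2 | step 5 | 1-ethoxy-3,5-bis(methoxymethoxy)benzene | CCOc1cc(OCOC)cc(OCOC)c1
F3 | step 5 | [4-ethoxy-2,6-bis(methoxymethoxy)phenyl]boronic acid | CCOc1cc(OCOC)c(B(O)O)c(OCOC)c1
F4 | step 5 | tert-butyl 2-[4-ethoxy-2,6-bis(methoxymethoxy)phenyl]-3,4-dimethoxybenzoate | CCOc1cc(OCOC)c(-c2c(C(=O)OC(C)(C)C)ccc(OC)c2OC)c(OCOC)c1
F5 | step 4 | 1-tert-butyl 2-methyl 3,4-dimethoxybenzene-1,2-dicarboxylate | COC(=O)c1c(C(=O)OC(C)(C)C)ccc(OC)c1OC
F6 | step 4 | tert-butyl 2-(2,2-dibromoacetyl)-3,4-dimethoxybenzoate | COc1ccc(C(=O)OC(C)(C)C)c(C(=O)C(Br)Br)c1OC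
F7 | step 8 | 3-ethoxy-1-hydroxy-9,10-dimethoxy-6-oxo-6H-benzo[c]chromene-2-carbaldehyde | CCOc1cc2OC(=O)c3ccc(OC)c(OC)c3-c2c(O)c1C=O
F8 | step 8 | 3-ethoxy-1-hydroxy-2-(1-hydroxyethyl)-9,10-dimethoxy-6H-benzo[c]chromen-6-one (racemic) | CCOc1cc2OC(=O)c3ccc(OC)c(OC)c3-c2c(O)c1C(C)O
F9 | step 12 | benzyl 3,4-bis(benzyloxy)-2-{5,7-bis(benzyloxy)-2-[3,4-bis(benzyloxy)phenyl]-4-oxo-4H-chromen-8-yl}benzoate | O=C(OCc1ccccc1)c1ccc(OCc2ccccc2)c(OCc2ccccc2)c1-c1c(OCc2ccccc2)cc(OCc2ccccc2)c2c(=O)cc(-c3ccc(OCc4ccccc4)c(OCc4ccccc4)c3)oc12
A1 | alternative 1 | tert-butyl 2-[2-(3,4-dimethoxyphenyl)-5-hydroxy-7-methoxy-4-oxo-4H-chromen-8-yl]-3,4-dimethoxybenzoate | CC(C)(C)OC(=O)c1ccc(OC)c(OC)c1-c1c(OC)cc(O)c2c(=O)cc(-c3ccc(OC)c(OC)c3)oc12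
A2 | alternative 1 | tert-butyl 2-[2,4-dimethoxy-4-(trimethylsilyloxy)buta-1,3-dien-1-yl]-3,4-dimethoxybenzoate (double-bond geometry not specified) | CC(C)(C)OC(=O)c1ccc(OC)c(OC)c1C=C(OC)C=C(OC)O[Si](C)(C)C
A3 | alternative 1 | 2-(3,4-dimethoxyphenyl)-5-(phenylsulfinyl)-4H-pyran-4-one (racemic at sulfur) | O=S(c1ccccc1)c1coc(-c2ccc(OC)c(OC)c2)cc1=O
A4 | alternative 2 | lactone between O7 and the ring D carboxyl of 2-[2-(3,4-dimethoxyphenyl)-7-hydroxy-5-methoxy-4-oxo-4H-chromen-8-yl]-3,4-dimethoxybenzoic acid | COc1ccc(cc1OC)-c1cc(=O)c2c(OC)cc3OC(=O)c4ccc(OC)c(OC)c4-c3c2o1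
A5 | alternative 2 | 2-(3,4-dimethoxyphenyl)-5-methoxy-4-oxo-4H-chromen-7-yl 2-bromo-3,4-dimethoxybenzoate | COc1ccc(cc1OC)-c1cc(=O)c2c(OC)cc(OC(=O)c3ccc(OC)c(OC)c3Br)cc2o1
A6 | alternative 3 | methyl 2-[2-(3,4-dimethoxyphenyl)-5,7-dimethoxy-4-oxo-4H-chromen-8-yl]-3-hydroxy-4-methoxybenzoate | COC(=O)c1ccc(OC)c(O)c1-c1c(OC)cc(OC)c2c(=O)cc(-c3ccc(OC)c(OC)c3)oc12
A7 | alternative 3 | methyl 3-[2-(3,4-dimethoxyphenyl)-5,7-dimethoxy-4-oxo-4H-chromen-8-yl]prop-2-ynoate | COC(=O)C#Cc1c(OC)cc(OC)c2c(=O)cc(-c3ccc(OC)c(OC)c3)oc12
A8 | alternative 3 | 3-methoxyfuran | COc1ccoc1
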